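**Plan**
- Retrosynthesis: the six phenols are unmasked last from methyl ethers. The cuts then follow in this order: the C7–C(=O) bond of the dihydrochalcone side chain (Friedel–Crafts acylation), the C1''–C2'' and C5''–C6'' bonds of the 2,4-dihydroxybenzoyl ring (Diels–Alder benzannulation), the ketone–alkyne bond (Weinreb ketone synthesis), and C3–C3a and O1–C2 of the benzofuran.
- Enabling feature: the ring on the C3 ketone carries hydroxyls at C2'' and C4'', ortho and para to the acyl-bearing C1''. C2''–C5'' therefore map onto a 1-methoxy-1,3-bis(trimethylsilyloxy)butadiene, and C1''/C6'' onto the two carbons of a benzofuran-3-yl ethynyl ketone.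
- Forward order: the furan ring arises first (O1–C2 by oxa-Michael addition, C3–C3a by Pd-catalysed oxidative cyclisation). The ester is then taken through the Weinreb amide to the ynone. The resorcinol ring is built by [4+2] cycloaddition and aromatisation, followed by O-methylation, C7 acylation and global demethylation.
- Stereochemistry: the target has no stereocentre and no stereogenic double bond. The enol ether geometries and the sp3 acetal carbon of the cycloadduct are transient.

Key step: step 7

Remark: the enol ether geometries drawn for the aryloxyacrylate, the silyl enol ether and the diene are the expected major isomers. Each is erased in the following step, so isomer mixtures can be carried through.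

**Route**

Step 1
Reactants: 1 3,5-dimethoxyphenol; 2 ethyl 3-(4-methoxyphenyl)prop-2-ynoate
Product: 3 ethyl (2Z)-3-(3,5-dimethoxyphenoxy)-3-(4-methoxyphenyl)prop-2-enoate
Conditions: K2CO3 (0.3 equiv), DMF, 100 °C
Reagents that add atoms: none
Why: Base-mediated oxa-Michael addition of the phenoxide to the β-carbon of the aryl propiolate, where anti addition should favour the Z enol ether and the geometry is of no consequence for step 2.

Step 2
Reactants: 3 ethyl (2Z)-3-(3,5-dimethoxyphenoxy)-3-(4-methoxyphenyl)prop-2-enoate
Product: 4 ethyl 4,6-dimethoxy-2-(4-methoxyphenyl)-1-benzofuran-3-carboxylate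
Conditions: Pd(OAc)2 (5 mol %), PPh3 (5 mol %), CF3CO2Ag (2 equiv), PhH, 110 °C, sealed tube, air
Reagents that add atoms: none
Why: Pd(OAc)2-catalysed intramolecular dehydrogenative C–H/C–H coupling of a 3-aryloxyacrylate to a benzofuran, in which divalent palladium metallates one of the two equivalent, strongly activated ortho carbons of the phenoxy ring, couples it to the acrylate α-carbon, and CF3CO2Ag returns zerovalent palladium to the divalent state.

Step 3
Reactants: 4 ethyl 4,6-dimethoxy-2-(4-methoxyphenyl)-1-benzofuran-3-carboxylate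
Product: 5 N,4,6-trimethoxy-2-(4-methoxyphenyl)-N-methyl-1-benzofuran-3-carboxamide
Conditions: MeNH(OMe)·HCl (3 equiv), iPrMgCl (6 equiv), THF, −20 → 0 °C
Reagents that add atoms: N,O-dimethylhydroxylamine hydrochloride, SMILES CNOC.Cl
Why: Weinreb amide formation by aminolysis of the ester with the small, strongly nucleophilic chloromagnesium amide of N,O-dimethylhydroxylamine, conditions that leave the methyl ethers and the benzofuran untouched.

Step 4
Reactants: 5 N,4,6-trimethoxy-2-(4-methoxyphenyl)-N-methyl-1-benzofuran-3-carboxamide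
Product: 6 1-[4,6-dimethoxy-2-(4-methoxyphenyl)-1-benzofuran-3-yl]prop-2-yn-1-one
Conditions: HC≡CMgBr (3 equiv), THF, 0 °C → rt; inverse quench into cold aq NaHSO4
Reagents that add atoms: ethynylmagnesium bromide, SMILES C#C[Mg]Br
Why: Weinreb ketone synthesis, in which the chelated tetrahedral magnesium adduct stops the addition at the ketone stage and the cold acidic quench protonates the released amine so that it cannot add to the ynone.

Step 5
Reactants: 7 methyl acetoacetate
Product: 8 methyl (2E)-3-(trimethylsilyloxy)but-2-enoate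
Conditions: TMSCl, Et3N, hexane, rt
Reagents that add atoms: chlorotrimethylsilane, SMILES C[Si](C)(C)Cl
Why: Silyl enol ether formation by O-silylation of the readily enolised β-keto ester with TMSCl and Et3N.

Step 6
Reactants: 8 methyl (2E)-3-(trimethylsilyloxy)but-2-enoate
Product: 9 (1Z)-1-methoxy-1,3-bis(trimethylsilyloxy)buta-1,3-diene
Conditions: LDA, THF, −78 °C; TMSCl, −78 °C → rt; distilled and used fresh
Reagents that add atoms: chlorotrimethylsilane, SMILES C[Si](C)(C)Cl
Why: γ-Deprotonation of the silyloxy crotonate by LDA gives the extended ester dienolate, which is trapped on the ester oxygen as the ketene silyl acetal (standard preparation of 1-alkoxy-1,3-bis(silyloxy) dienes).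

Step 7
Reactants: 6 1-[4,6-dimethoxy-2-(4-methoxyphenyl)-1-benzofuran-3-yl]prop-2-yn-1-one; 9 (1Z)-1-methoxy-1,3-bis(trimethylsilyloxy)buta-1,3-diene
Product: 12 (2,4-dihydroxyphenyl)[4,6-dimethoxy-2-(4-methoxyphenyl)-1-benzofuran-3-yl]methanone, via cyclohexa-1,4-diene cycloadduct 10 (not isolated), via aryl bis(trimethylsilyl) ether 11 (not isolated)
Conditions: 9 (2.5 equiv), PhMe, 90 °C; then 1 M HCl, THF, rt
Reagents that add atoms: none
Why: Normal-electron-demand Diels–Alder reaction between the electron-rich ketene-acetal diene and the electron-poor terminal ynone, of the type known for 1-alkoxy-3-silyloxy and 1-alkoxy-1,3-bis(silyloxy) dienes with acetylenic ketones and esters, followed by aromatisation. The six-membered carbocycle closes in a single intermolecular [4+2] event, probably asynchronous, in which the CH2 terminus of 9 (largest HOMO coefficient) bonds to the terminal alkyne carbon of 6 (largest LUMO coefficient) to give C5''–C6'', and the acetal carbon bonds to the carbon next to the ketone to give C1''–C2''. Cycloadduct 10 loses methanol by 1,4-elimination across the ring to give the aromatic bis(silyl) ether 11, and dilute acid cleaves both Si–O bonds to release resorcinol 12. No stereocentre remains, because the acetal carbon of 10 forms as a racemate and is flattened on aromatisation. The selectivity needed is the orientation that places the two oxygens ortho and para rather than meta to the ketone, and it is secured by the matched polarisation of the two partners and by the unhindered terminal CH of the ynone. Heating without a Lewis acid keeps the reaction on the cycloaddition path and away from 1,2-addition to the carbonyl or Michael–aldol condensation, and the methyl ethers, the anisyl group and the benzofuran are inert to the heat and to the dilute acid.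

Step 8
Reactants: 12 (2,4-dihydroxyphenyl)[4,6-dimethoxy-2-(4-methoxyphenyl)-1-benzofuran-3-yl]methanone
Product: 13 (2,4-dimethoxyphenyl)[4,6-dimethoxy-2-(4-methoxyphenyl)-1-benzofuran-3-yl]methanone
Conditions: MeI (4 equiv), K2CO3 (4 equiv), DMF, 50 °C
Reagents that add atoms: iodomethane, SMILES CI
Why: Williamson O-methylation of both phenols (the hydrogen-bonded C2'' hydroxyl needs the polar solvent and gentle warming), so that the next step can neither O-acylate nor C-acylate the resorcinol ring.

Step 9
Reactants: 13 (2,4-dimethoxyphenyl)[4,6-dimethoxy-2-(4-methoxyphenyl)-1-benzofuran-3-yl]methanone; 14 3-(4-methoxyphenyl)propanoic acid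
Product: 16 1-[3-(2,4-dimethoxybenzoyl)-4,6-dimethoxy-2-(4-methoxyphenyl)-1-benzofuran-7-yl]-3-(4-methoxyphenyl)propan-1-one, via acyl trifluoroacetate 15 (not isolated)
Conditions: 14 (1.3 equiv), TFAA (3 equiv), H3PO4 (cat), CH2Cl2, 0 °C → rt; aq NaHCO3
Reagents that add atoms: none
Why: Friedel–Crafts acylation by the mixed acyl trifluoroacetate (TFAA-mediated acylation with a carboxylic acid), expected at C7 because that carbon is ortho to O1 and to the C6 methoxy and para to the C4 methoxy and is less hindered than C5 between two methoxy groups, while the dimethoxybenzoyl ring is deactivated by its ketone and the anisyl rings carry a single donor.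

Step 10
Reactants: 16 1-[3-(2,4-dimethoxybenzoyl)-4,6-dimethoxy-2-(4-methoxyphenyl)-1-benzofuran-7-yl]-3-(4-methoxyphenyl)propan-1-one
Product: 17 1-[3-(2,4-dihydroxybenzoyl)-4,6-dihydroxy-2-(4-hydroxyphenyl)-1-benzofuran-7-yl]-3-(4-hydroxyphenyl)propan-1-one
Conditions: BBr3 (15 equiv), CH2Cl2, −78 °C → rt; then H2O, 0 °C
Reagents that add atoms: none
Why: BBr3 cleavage of aryl methyl ethers (boron–oxygen complexation, then bromide attack on the methyl group) should remove all six methyl groups, the ethers next to the two ketones going fastest through chelation, while both ketones and the benzofuran are inert.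

**Compound list**
1 | 3,5-dimethoxyphenol | COc1cc(O)cc(OC)c1 | starting material
2 | ethyl 3-(4-methoxyphenyl)prop-2-ynoate | CCOC(=O)C#Cc1ccc(OC)cc1 | starting material
3 | ethyl (2Z)-3-(3,5-dimethoxyphenoxy)-3-(4-methoxyphenyl)prop-2-enoate | CCOC(=O)/C=C(\Oc1cc(OC)cc(OC)c1)c1ccc(OC)cc1 | intermediate
4 | ethyl 4,6-dimethoxy-2-(4-methoxyphenyl)-1-benzofuran-3-carboxylate | CCOC(=O)c1c(-c2ccc(OC)cc2)oc2cc(OC)cc(OC)c12 | intermediate
5 | N,4,6-trimethoxy-2-(4-methoxyphenyl)-N-methyl-1-benzofuran-3-carboxamide | CON(C)C(=O)c1c(-c2ccc(OC)cc2)oc2cc(OC)cc(OC)c12 | intermediate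
6 | 1-[4,6-dimethoxy-2-(4-methoxyphenyl)-1-benzofuran-3-yl]prop-2-yn-1-one | C#CC(=O)c1c(-c2ccc(OC)cc2)oc2cc(OC)cc(OC)c12 | intermediate
7 | methyl acetoacetate | COC(=O)CC(C)=O | starting material
8 | methyl (2E)-3-(trimethylsilyloxy)but-2-enoate | COC(=O)/C=C(\C)O[Si](C)(C)C | intermediate
9 | (1Z)-1-methoxy-1,3-bis(trimethylsilyloxy)buta-1,3-diene | CO/C(O[Si](C)(C)C)=C/C(=C)O[Si](C)(C)C | intermediate
10 | racemic [4,6-dimethoxy-2-(4-methoxyphenyl)-1-benzofuran-3-yl][6-methoxy-4,6-bis(trimethylsilyloxy)cyclohexa-1,4-dien-1-yl]methanone (formed in the flask) | COc1ccc(cc1)-c1oc2cc(OC)cc(OC)c2c1C(=O)C1=CCC(O[Si](C)(C)C)=CC1(OC)O[Si](C)(C)C | intermediate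
11 | [2,4-bis(trimethylsilyloxy)phenyl][4,6-dimethoxy-2-(4-methoxyphenyl)-1-benzofuran-3-yl]methanone (formed in the flask) | COc1ccc(cc1)-c1oc2cc(OC)cc(OC)c2c1C(=O)c1ccc(O[Si](C)(C)C)cc1O[Si](C)(C)C | intermediate
12 | (2,4-dihydroxyphenyl)[4,6-dimethoxy-2-(4-methoxyphenyl)-1-benzofuran-3-yl]methanone | COc1ccc(cc1)-c1oc2cc(OC)cc(OC)c2c1C(=O)c1ccc(O)cc1O | intermediate
13 | (2,4-dimethoxyphenyl)[4,6-dimethoxy-2-(4-methoxyphenyl)-1-benzofuran-3-yl]methanone | COc1ccc(cc1)-c1oc2cc(OC)cc(OC)c2c1C(=O)c1ccc(OC)cc1OC | intermediate
14 | 3-(4-methoxyphenyl)propanoic acid | COc1ccc(CCC(O)=O)cc1 | starting material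
15 | 3-(4-methoxyphenyl)propanoic trifluoroacetic anhydride (formed in the flask) | COc1ccc(CCC(=O)OC(=O)C(F)(F)F)cc1 | intermediate
16 | 1-[3-(2,4-dimethoxybenzoyl)-4,6-dimethoxy-2-(4-methoxyphenyl)-1-benzofuran-7-yl]-3-(4-methoxyphenyl)propan-1-one | COc1ccc(CCC(=O)c2c(OC)cc(OC)c3c(C(=O)c4ccc(OC)cc4OC)c(-c4ccc(OC)cc4)oc23)cc1 | intermediate
17 | 1-[3-(2,4-dihydroxybenzoyl)-4,6-dihydroxy-2-(4-hydroxyphenyl)-1-benzofuran-7-yl]-3-(4-hydroxyphenyl)propan-1-one | O=C(CCc1ccc(O)cc1)c1c(O)cc(O)c2c(C(=O)c3ccc(O)cc3O)c(-c3ccc(O)cc3)oc12 | target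

**Step count and risks**

Total step count: 10. Longest linear sequence: 8 (steps 1, 2, 3, 4, 7, 8, 9, 10); steps 5 and 6 form the diene branch.

Steps most likely to fail:

1. Step 7, the benzannulation. The cycloaddition may be slow, because the ynone carbonyl is twisted by the flanking C2 aryl and C4 methoxy groups and is electronically damped by the benzofuran oxygen. That leaves time for thermal decomposition or protodesilylation of the diene. The reaction may also drift into a stepwise Michael–aldol condensation that joins the benzofuran directly to the new ring. The fallback gives up the cycloaddition; it sets out from 5 and comes back to the route at 13. 1-Bromo-2,4-dimethoxybenzene would be treated with n-BuLi in THF at −78 °C to give (2,4-dimethoxyphenyl)lithium F1, which is added to Weinreb amide 5 at −78 → 0 °C. Quenching with water should give diaryl ketone 13 directly by Weinreb ketone synthesis. Steps 4 to 8 are then bypassed and steps 9 and 10 follow unchanged.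

2. Step 9, the C7 acylation. The acyl group may enter at the wrong carbon (C5, or C5'' of the dimethoxybenzoyl ring), or the arene may be trifluoroacetylated instead. The fallback sets out from 13 and comes back at 16; it uses a weaker and bulkier electrophile and builds the ketone in two further operations. Vilsmeier–Haack formylation (POCl3, DMF, 0 → 60 °C) should give the C7 iminium chloride F2. Aqueous NaOAc work-up should hydrolyse it to 3-(2,4-dimethoxybenzoyl)-4,6-dimethoxy-2-(4-methoxyphenyl)-1-benzofuran-7-carbaldehyde F3. [2-(4-Methoxyphenyl)ethyl]magnesium bromide F4, made from 1-(2-bromoethyl)-4-methoxybenzene and Mg turnings in THF, would be added at −78 °C. The aldehyde should react far faster than the hindered, donor-substituted diaryl ketone, giving the racemic secondary alcohol {7-[1-hydroxy-3-(4-methoxyphenyl)propyl]-4,6-dimethoxy-2-(4-methoxyphenyl)-1-benzofuran-3-yl}(2,4-dimethoxyphenyl)methanone F5. Dess–Martin oxidation in CH2Cl2 should then give 16.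

3. Step 3, the Weinreb amide formation. Aminolysis may stop short, because the ester is flanked by the C2 aryl and the C4 methoxy group and is electronically deactivated as a vinylogous carbonate. The fallback sets out from 4 and comes back at 5; it replaces ester aminolysis by acylation with an acid chloride. Saponification (KOH, EtOH–H2O, reflux; then HCl) should give 4,6-dimethoxy-2-(4-methoxyphenyl)-1-benzofuran-3-carboxylic acid F6. (COCl)2 with catalytic DMF in CH2Cl2 should convert it into 4,6-dimethoxy-2-(4-methoxyphenyl)-1-benzofuran-3-carbonyl chloride F7. Reaction of F7 with MeNH(OMe)·HCl and Et3N at 0 °C should give 5.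

**Further compounds**
F1 | step 7 | (2,4-dimethoxyphenyl)lithium | [Li]c1ccc(OC)cc1OC
F2 | step 9 | N-{[3-(2,4-dimethoxybenzoyl)-4,6-dimethoxy-2-(4-methoxyphenyl)-1-benzofuran-7-yl]methylidene}-N-methylmethanaminium chloride | C[N+](C)=Cc1c(OC)cc(OC)c2c(C(=O)c3ccc(OC)cc3OC)c(-c3ccc(OC)cc3)oc12.[Cl-]
F3 | step 9 | 3-(2,4-dimethoxybenzoyl)-4,6-dimethoxy-2-(4-methoxyphenyl)-1-benzofuran-7-carbaldehyde | O=Cc1c(OC)cc(OC)c2c(C(=O)c3ccc(OC)cc3OC)c(-c3ccc(OC)cc3)oc12
F4 | step 9 | [2-(4-methoxyphenyl)ethyl]magnesium bromide | COc1ccc(CC[Mg]Br)cc1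
F5 | step 9 | racemic {7-[1-hydroxy-3-(4-methoxyphenyl)propyl]-4,6-dimethoxy-2-(4-methoxyphenyl)-1-benzofuran-3-yl}(2,4-dimethoxyphenyl)methanone | COc1ccc(CCC(O)c2c(OC)cc(OC)c3c(C(=O)c4ccc(OC)cc4OC)c(-c4ccc(OC)cc4)oc23)cc1
F6 | step 3 | 4,6-dimethoxy-2-(4-methoxyphenyl)-1-benzofuran-3-carboxylic acid | OC(=O)c1c(-c2ccc(OC)cc2)oc2cc(OC)cc(OC)c12
F7 | step 3 | 4,6-dimethoxy-2-(4-methoxyphenyl)-1-benzofuran-3-carbonyl chloride | ClC(=O)c1c(-c2ccc(OC)cc2)oc2cc(OC)cc(OC)c12
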